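A flat start looks like a dead time, yet a rate that grows from nothing has none, so don't subtract a lag from these curves.

| setting | south | south-east | red | green | amber |
|---|---|---|---|---|---|
| substrate | 0.12 M | 0.50 M | 0.25 M | 0.25 M | 0.25 M |
| precatalyst | 17 mM | 17 mM | 17 mM | 17 mM | 17 mM |
| temperature | 15 °C | 30 °C | 40 °C | 20 °C |  |
| remark | run made earlier | run made earlier |  |  | at 20 °C until 5.0 h, from then on at 40 °C |
| time |  |  | 10 h | 10 h | 10 h |

| run | time / h | target / % |
|---|---|---|
| south | 3.00 | 0 |
| south | 6.00 | 4 |
| south | 15.0 | 26 |
| south | 40.0 | 77 |
| south-east | 5.00 | 36 |
| south-east | 10.0 | 73 |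
| south-east | 15.0 | 81 |
| south-east | 20.0 | 83 |

(readings scatter by 1.5 percentage points)

- in a conversion other conformer counts as not yet reacted

- the flask with the highest amount of target, in percent of the substrate charged ("all alike" if they lie within 1.5 percentage points) (red / green / amber / all alike)
- final target, as a percentage of the substrate charged, in red
- final target, as a percentage of the substrate charged, in green
- final target, as a percentage of the substrate charged, in amber

Suppose precatalyst turns slowly into catalyst, so that c(catalyst) rises in proportion to t, and target forms at a rate proportional to c(catalyst) times c(substrate). That is a pseudo-first-order decay whose constant grows with time. Integrating puts a square in the exponent, with y∞ the plateau, which I take from the last south-east reading, 83.0%: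

y = y∞ · (1 − exp(−(t/τ)^2))

One reading from each run gives τ:

south: τ = 24.5 h
south-east: τ = 6.63 h

This τ, the waking time, is the time at which the exponent reaches one. As a check, the south τ returns 77.2% at 40.0 h, where the unused reading is 77%.

I draw ln τ as a straight line in temperature, a rough stand-in for Arrhenius behaviour, and take τ as independent of the substrate charge:

green: τ = 15.8 h, y = 27.3%
red: τ = 2.78 h, y = 83.0%

For amber I add the exponents of its cold and hot halves, counting the hot half as if it started afresh:

amber: y = 80.1%

So my order puts red ahead of amber, and amber ahead of green.

The forecast also names red, with red 81% (72% to 88%), green 35% (24% to 47%) and amber 79% (68% to 87%). Of red it says “so red reaches the ceiling, perhaps slightly lower when hotter”. My green lies lower than its figure.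

The flasks give red 79.2%, green 26.9% and amber 75.4%, so red leads.

    substrate ⇌ other conformer (K = 0.230, k = 6.80 × 10⁻⁵ /s, Ea = 98.0 kJ/mol, ΔH = 3.00 kJ/mol)
    substrate + catalyst → catalyst + target (k = 0.0150 /M/s, Ea = 45.0 kJ/mol)
    catalyst + other conformer → catalyst + isomer of the product (k = 0.0220 /M/s, Ea = 64.0 kJ/mol)
    precatalyst → catalyst (k = 7.90 × 10⁻⁵ /s, Ea = 90.0 kJ/mol)
    (constants at 40 °C)

At 10.0 h, green held 23.6% of its charge as catalyst and 76.4% as precatalyst, and its target of 26.9% stood beside my 27.3% from τ = 15.8 h. The time allowed is the main reason for green's shortfall: green gives 26.9% at 10 h, and 87.7% when left ten times as long. The repeat of red at 15 °C shares the south temperature but has twice the substrate, and the south τ of 24.5 h reckons 12.7% for it, where that flask holds 12.3%.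

The runs are simulated with constants of no real substance; the scatter is artificial.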